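**Strategy**

The route rests on opening the ten-membered carbocycle at C1–C2 (germacrane numbering, defined below), the bond between the enal β-carbon and an unactivated methylene. The key step, a one-pot 9-BBN hydroboration and intramolecular B-alkyl Suzuki–Miyaura coupling, closes ring C1–C10 and at the same time creates the trisubstituted C1=C10 alkene with the geometry stored in a vinyl iodide. It exploits three folding elements of the target: the ring-cis C1=C10 alkene (C2 cis to C9), the ring-cis C4=C5 alkene (C3 cis to C6) and the trans-fused C6–C7 γ-lactone. The precursor is a trans-α-methylene-γ-butyrolactone bearing a 2-substituted buta-1,3-dienyl arm at C6 and an iodoalkenyl arm at C7.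

Key step: step 15

Remark on numbering: ring carbons are C1–C10, the lactone carbons C11 and C12 with its methylene C13, the formyl carbon C14 and the hydroxymethyl carbon C15. The target is 6R,7R,8R with a 2S ester side chain, a trans-fused lactone and two ring-cis ring alkenes.

Assumption: in step 11 the (S,S) antipode of ProPhenol is taken as the one that delivers the R carbinol; if the facial sense with this aldehyde is the reverse, the (R,R) ligand is used.

**Route**

Step 1
Reactants: 1 but-2-yne-1,4-diol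
Product: 2 4-{[tert-butyl(diphenyl)silyl]oxy}but-2-yn-1-ol
Conditions: NaH (1.0 equiv), THF, 0 °C; then TBDPSCl (1.0 equiv), rt
Reagents that add atoms: tert-butyl(chloro)diphenylsilane, CC(C)(C)[Si](Cl)(c1ccccc1)c1ccccc1
Why: Williamson-type O-silylation of the monosodium alkoxide of the symmetrical diol should give mainly the mono-ether, unreacted diol being removed with water.

Step 2
Reactants: 2 4-{[tert-butyl(diphenyl)silyl]oxy}but-2-yn-1-ol
Product: 4 (2Z)-4-{[tert-butyl(diphenyl)silyl]oxy}-3-iodobut-2-en-1-ol, via cyclic sodium alkenylalanate 3 (not isolated)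
Conditions: NaAlH2(OCH2CH2OCH3)2 (1.5 equiv), THF, 0 °C; then I2, −78 °C to 0 °C
Reagents that add atoms: iodine, II
Why: Hydroxyl-directed trans-hydroalumination of the propargylic alcohol places aluminium on C4 inside a five-membered alkoxyalanate, and iodinolysis with retention should give the Z iodide with iodine cis to C6, the low temperature keeping the β-silyloxy alanate from eliminating to an allene.

Step 3
Reactants: 4 (2Z)-4-{[tert-butyl(diphenyl)silyl]oxy}-3-iodobut-2-en-1-ol; 5 tributyl(ethenyl)stannane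
Product: 6 (2E)-3-({[tert-butyl(diphenyl)silyl]oxy}methyl)penta-2,4-dien-1-ol
Conditions: Pd(PPh3)4 (5 mol %), CuI (10 mol %), DMF, 40 °C
Reagents that add atoms: none
Why: Stille coupling proceeds with retention at the sp2 carbon, so the vinyl group (C3=C2) ends up cis to C6 as the ring-cis C4=C5 geometry demands.

Step 4
Reactants: 6 (2E)-3-({[tert-butyl(diphenyl)silyl]oxy}methyl)penta-2,4-dien-1-ol
Product: 7 (2E)-3-({[tert-butyl(diphenyl)silyl]oxy}methyl)penta-2,4-dienal
Conditions: MnO2 (20 equiv), CH2Cl2, rt; used at once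
Reagents that add atoms: none
Why: MnO2 oxidises the primary allylic alcohol selectively to the enal without touching the diene geometry, and the cis-dienal is used immediately because it can isomerise or electrocyclise on standing.

Step 5
Reactants: 8 diethyl propanedioate; 9 2-bromo-1,1-diethoxyethane
Product: 10 diethyl (2,2-diethoxyethyl)propanedioate
Conditions: NaOEt, NaI (cat.), EtOH, reflux
Reagents that add atoms: none
Why: Malonic ester alkylation (SN2, iodide-assisted) of the sodium enolate with the primary bromide installs C9 and C8, the latter as a masked aldehyde.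

Step 6
Reactants: 10 diethyl (2,2-diethoxyethyl)propanedioate; 11 triiodomethane
Product: 12 diethyl (2,2-diethoxyethyl)(diiodomethyl)propanedioate
Conditions: NaH, Et2O, reflux; then CHI3, reflux
Reagents that add atoms: none
Why: C-Diiodomethylation of the malonate anion with iodoform (capture of diiodocarbene) attaches C1 to the carbon that becomes C10.

Step 7
Reactants: 12 diethyl (2,2-diethoxyethyl)(diiodomethyl)propanedioate
Product: 14 (2E)-2-(2,2-diethoxyethyl)-3-iodoprop-2-enoic acid, via dipotassium malonate salt 13 (not isolated)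
Conditions: KOH, EtOH/H2O (3:1), reflux; then cold 1 M HCl to pH 4
Reagents that add atoms: potassium hydroxide, [K+].[OH-]
Why: Saponification followed by decarboxylative anti-elimination of iodide is the established route from 2-alkyl-2-(diiodomethyl)malonates to E-3-iodoacrylic acids, here placing iodine cis to the C9 chain and trans to the carboxyl carbon C14.

Step 8
Reactants: 14 (2E)-2-(2,2-diethoxyethyl)-3-iodoprop-2-enoic acid
Product: 15 (2E)-2-(2,2-diethoxyethyl)-3-iodoprop-2-en-1-ol
Conditions: LiAlH4, Et2O, 0 °C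
Reagents that add atoms: none
Why: LiAlH4 reduces the carboxylic acid to the primary allylic alcohol at 0 °C without attacking the vinyl iodide or the acetal.

Step 9
Reactants: 15 (2E)-2-(2,2-diethoxyethyl)-3-iodoprop-2-en-1-ol
Product: 16 1-({[(2E)-2-(2,2-diethoxyethyl)-3-iodoprop-2-en-1-yl]oxy}methyl)-4-methoxybenzene
Conditions: NaH, PMBCl, n-Bu4NI (cat.), THF/DMF, 0 °C to rt
Reagents that add atoms: 4-methoxybenzyl chloride, COc1ccc(CCl)cc1
Why: Williamson etherification protects the C14 hydroxyl as a PMB ether that is orthogonal to the silyl ether and to every later ester.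

Step 10
Reactants: 16 1-({[(2E)-2-(2,2-diethoxyethyl)-3-iodoprop-2-en-1-yl]oxy}methyl)-4-methoxybenzene
Product: 17 (3E)-4-iodo-3-{[(4-methoxyphenyl)methoxy]methyl}but-3-enal
Conditions: AcOH/H2O/THF (4:1:1), 40 °C; used crude
Reagents that add atoms: water, O
Why: Mild aqueous acid hydrolyses the diethyl acetal to the C8 aldehyde while the PMB ether survives, and the β,γ-unsaturated aldehyde is used crude so that the C1=C10 double bond does not migrate into conjugation.

Step 11
Reactants: 17 (3E)-4-iodo-3-{[(4-methoxyphenyl)methoxy]methyl}but-3-enal; 18 methyl prop-2-ynoate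
Product: 19 methyl (4R,6E)-4-hydroxy-7-iodo-6-{[(4-methoxyphenyl)methoxy]methyl}hept-6-en-2-ynoate
Conditions: Me2Zn (3 equiv), (S,S)-ProPhenol (20 mol %), toluene, 4 °C
Reagents that add atoms: none
Why: Zinc–ProPhenol-catalysed asymmetric alkynylation adds the zinc acetylide of methyl propiolate to one aldehyde face under ligand control and sets C8 as R, the alkyne carbons becoming C7 and C11 and the ester carbon C12.

Step 12
Reactants: 19 methyl (4R,6E)-4-hydroxy-7-iodo-6-{[(4-methoxyphenyl)methoxy]methyl}hept-6-en-2-ynoate; 20 (2S)-2-methylbutanoic acid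
Product: 21 methyl (4R,6E)-7-iodo-6-{[(4-methoxyphenyl)methoxy]methyl}-4-{[(2S)-2-methylbutanoyl]oxy}hept-6-en-2-ynoate
Conditions: DCC, DMAP (5 mol %), CH2Cl2, −20 to 0 °C
Reagents that add atoms: none
Why: Steglich esterification acylates the propargylic alcohol with retention at C8 and, at low temperature with little DMAP, should neither epimerise the α-stereocentre of the acid nor isomerise the ynoate.

Step 13
Reactants: 21 methyl (4R,6E)-7-iodo-6-{[(4-methoxyphenyl)methoxy]methyl}-4-{[(2S)-2-methylbutanoyl]oxy}hept-6-en-2-ynoate; 22 2-(iodomethyl)-4,4,5,5-tetramethyl-1,3,2-dioxaborolane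
Product: 24 methyl (2Z,4R,6E)-7-iodo-6-{[(4-methoxyphenyl)methoxy]methyl}-4-{[(2S)-2-methylbutanoyl]oxy}-2-[(4,4,5,5-tetramethyl-1,3,2-dioxaborolan-2-yl)methyl]hepta-2,6-dienoate, via aluminium allenoate 23 (not isolated)
Conditions: i-Bu2AlH (1.2 equiv), HMPA (2.5 equiv), THF, 0 °C; then ICH2Bpin, 0 °C to rt
Reagents that add atoms: none
Why: Conjugate hydroalumination of the ynoate by the i-Bu2AlH–HMPA complex, which spares isolated esters, gives an aluminium allenoate whose C-alkylation by the iodomethylboronate (boron ate complex, 1,2-shift with loss of iodide) occurs on the side of H7, so that C8 ends up cis to the ester and trans to CH2Bpin.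

Step 14
Reactants: 24 methyl (2Z,4R,6E)-7-iodo-6-{[(4-methoxyphenyl)methoxy]methyl}-4-{[(2S)-2-methylbutanoyl]oxy}-2-[(4,4,5,5-tetramethyl-1,3,2-dioxaborolan-2-yl)methyl]hepta-2,6-dienoate; 7 (2E)-3-({[tert-butyl(diphenyl)silyl]oxy}methyl)penta-2,4-dienal
Product: 26 (4R,5R)-5-[(1E)-2-({[tert-butyl(diphenyl)silyl]oxy}methyl)buta-1,3-dien-1-yl]-4-[(1R,3E)-4-iodo-3-{[(4-methoxyphenyl)methoxy]methyl}-1-{[(2S)-2-methylbutanoyl]oxy}but-3-en-1-yl]-3-methylideneoxolan-2-one, via O-boryl homoallylic ester 25 (not isolated)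
Conditions: Sc(OTf)3 (10 mol %), toluene, −20 °C to rt; then PPTS (10 mol %), rt
Reagents that add atoms: none
Why: Lewis-acid-catalysed allylboration through a closed chair transition state converts the C8-trans-to-CH2B geometry into the anti adduct and hence, after lactonisation, the trans C6/C7 lactone, while allylic 1,3-strain with the cis ester holds H8 in the alkene plane so that the aldehyde should add anti to the C9 chain (acyloxy group outside), setting C6 and C7 as R relative to C8.

Step 15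
Reactants: 26 (4R,5R)-5-[(1E)-2-({[tert-butyl(diphenyl)silyl]oxy}methyl)buta-1,3-dien-1-yl]-4-[(1R,3E)-4-iodo-3-{[(4-methoxyphenyl)methoxy]methyl}-1-{[(2S)-2-methylbutanoyl]oxy}but-3-en-1-yl]-3-methylideneoxolan-2-one
Product: 28 (6R,7R,8R)-15-{[tert-butyl(diphenyl)silyl]oxy}-14-[(4-methoxyphenyl)methoxy]-8-{[(2S)-2-methylbutanoyl]oxy}germacra-1(10),4,11(13)-trien-12,6-olide (both ring alkenes ring-cis), via B-alkyl-9-BBN adduct 27 (not isolated)
Conditions: 9-BBN (1.5 equiv), THF, 0 °C to rt; then added over 12 h to Pd(dppf)Cl2 (20 mol %), AsPh3 (20 mol %), Cs2CO3 (3 equiv), DMF/THF/H2O, 50 °C, final 1 mM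
Reagents that add atoms: none
Why: 9-BBN adds anti-Markovnikov to the monosubstituted C2=C3 vinyl group of the diene (the acrylate-type C11=C13 methylene is electron-poor, C4=C5 and C1=C10 are trisubstituted) to give the primary C2 alkylborane; oxidative addition of the C1–I bond to zerovalent palladium, base-assisted transfer of the C2 alkyl group from boron to divalent palladium and reductive elimination then form the C1–C2 bond. The closest known reaction type is the B-alkyl Suzuki–Miyaura macrocyclisation. The ten-membered ring C1–C10 is closed by reductive elimination from an eleven-membered palladacycle, that is, by contraction with loss of the metal. No stereocentre is formed; the C1=C10 geometry (C2 cis to C9, trans to C14) is copied with retention from the vinyl iodide, and C6, C7 and C8 are untouched. The step needs cyclisation to beat oligomerisation, and oxidative addition at C1–I to beat ionisation of the allylic C6–O bond and Heck insertion into C11=C13; slow addition at about 1 mM, the fast-reacting iodide and the fold imposed by the two ring-cis alkenes and the trans-lactone are expected to secure this.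

Step 16
Reactants: 28 (6R,7R,8R)-15-{[tert-butyl(diphenyl)silyl]oxy}-14-[(4-methoxyphenyl)methoxy]-8-{[(2S)-2-methylbutanoyl]oxy}germacra-1(10),4,11(13)-trien-12,6-olide
Product: 29 (6R,7R,8R)-15-{[tert-butyl(diphenyl)silyl]oxy}-14-hydroxy-8-{[(2S)-2-methylbutanoyl]oxy}germacra-1(10),4,11(13)-trien-12,6-olide
Conditions: DDQ (1.5 equiv), CH2Cl2/pH 7 buffer (10:1), 0 °C
Reagents that add atoms: none
Why: DDQ removes the PMB ether by oxidative cleavage (benzylic hydride abstraction, then hydrolysis) without affecting the silyl ether, the esters or the isolated alkenes.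

Step 17
Reactants: 29 (6R,7R,8R)-15-{[tert-butyl(diphenyl)silyl]oxy}-14-hydroxy-8-{[(2S)-2-methylbutanoyl]oxy}germacra-1(10),4,11(13)-trien-12,6-olide
Product: 30 (6R,7R,8R)-15-{[tert-butyl(diphenyl)silyl]oxy}-8-{[(2S)-2-methylbutanoyl]oxy}-14-oxogermacra-1(10),4,11(13)-trien-12,6-olide
Conditions: MnO2 (20 equiv), CH2Cl2, rt
Reagents that add atoms: none
Why: MnO2 oxidises the primary allylic C14 alcohol to the enal, whose C1=C10 geometry (C2 trans to the formyl group) is already the thermodynamically preferred one.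

Step 18
Reactants: 30 (6R,7R,8R)-15-{[tert-butyl(diphenyl)silyl]oxy}-8-{[(2S)-2-methylbutanoyl]oxy}-14-oxogermacra-1(10),4,11(13)-trien-12,6-olide
Product: 31 (6R,7R,8R)-15-hydroxy-8-{[(2S)-2-methylbutanoyl]oxy}-14-oxogermacra-1(10),4,11(13)-trien-12,6-olide (target)
Conditions: HF·pyridine, pyridine/THF, 0 °C to rt
Reagents that add atoms: none
Why: Buffered HF·pyridine cleaves the primary silyl ether to the C15 alcohol under conditions that should leave the α-methylene lactone, the enal and the ester untouched.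

**Compound list**

1 | but-2-yne-1,4-diol | OCC#CCO | starting material
2 | 4-{[tert-butyl(diphenyl)silyl]oxy}but-2-yn-1-ol | OCC#CCO[Si](c1ccccc1)(c1ccccc1)C(C)(C)C | intermediate
3 | cyclic sodium alkenylalanate (five-membered O–C6–C5=C4–Al ring, Al bearing two 2-methoxyethoxy groups) | COCCO[Al-]1(OCCOC)OCC=C1CO[Si](c1ccccc1)(c1ccccc1)C(C)(C)C.[Na+] | intermediate
4 | (2Z)-4-{[tert-butyl(diphenyl)silyl]oxy}-3-iodobut-2-en-1-ol | OC/C=C(\I)CO[Si](c1ccccc1)(c1ccccc1)C(C)(C)C | intermediate
5 | tributyl(ethenyl)stannane | C=C[Sn](CCCC)(CCCC)CCCC | starting material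
6 | (2E)-3-({[tert-butyl(diphenyl)silyl]oxy}methyl)penta-2,4-dien-1-ol | OC/C=C(/CO[Si](c1ccccc1)(c1ccccc1)C(C)(C)C)C=C | intermediate
7 | (2E)-3-({[tert-butyl(diphenyl)silyl]oxy}methyl)penta-2,4-dienal | O=C/C=C(/CO[Si](c1ccccc1)(c1ccccc1)C(C)(C)C)C=C | intermediate
8 | diethyl propanedioate | CCOC(=O)CC(=O)OCC | starting material
9 | 2-bromo-1,1-diethoxyethane | CCOC(CBr)OCC | starting material
10 | diethyl (2,2-diethoxyethyl)propanedioate | CCOC(=O)C(CC(OCC)OCC)C(=O)OCC | intermediate
11 | triiodomethane | IC(I)I | starting material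
12 | diethyl (2,2-diethoxyethyl)(diiodomethyl)propanedioate | CCOC(=O)C(CC(OCC)OCC)(C(I)I)C(=O)OCC | intermediate
13 | dipotassium (2,2-diethoxyethyl)(diiodomethyl)propanedioate | [K+].[K+].[O-]C(=O)C(CC(OCC)OCC)(C(I)I)C([O-])=O | intermediate
14 | (2E)-2-(2,2-diethoxyethyl)-3-iodoprop-2-enoic acid | I/C=C(/C(O)=O)CC(OCC)OCC | intermediate
15 | (2E)-2-(2,2-diethoxyethyl)-3-iodoprop-2-en-1-ol | I/C=C(/CO)CC(OCC)OCC | intermediate
16 | 1-({[(2E)-2-(2,2-diethoxyethyl)-3-iodoprop-2-en-1-yl]oxy}methyl)-4-methoxybenzene | I/C=C(/COCc1ccc(OC)cc1)CC(OCC)OCC | intermediate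
17 | (3E)-4-iodo-3-{[(4-methoxyphenyl)methoxy]methyl}but-3-enal | I/C=C(/COCc1ccc(OC)cc1)CC=O | intermediate
18 | methyl prop-2-ynoate | COC(=O)C#C | starting material
19 | methyl (4R,6E)-4-hydroxy-7-iodo-6-{[(4-methoxyphenyl)methoxy]methyl}hept-6-en-2-ynoate | COC(=O)C#C[C@H](O)C/C(COCc1ccc(OC)cc1)=C\I | intermediate
20 | (2S)-2-methylbutanoic acid | OC(=O)[C@@H](C)CC | starting material
21 | methyl (4R,6E)-7-iodo-6-{[(4-methoxyphenyl)methoxy]methyl}-4-{[(2S)-2-methylbutanoyl]oxy}hept-6-en-2-ynoate | COC(=O)C#C[C@H](OC(=O)[C@@H](C)CC)C/C(COCc1ccc(OC)cc1)=C\I | intermediate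
22 | 2-(iodomethyl)-4,4,5,5-tetramethyl-1,3,2-dioxaborolane | ICB1OC(C)(C)C(C)(C)O1 | starting material
23 | diisobutylaluminium allenoate of 21 (O-aluminium ketene acetal, H added at C7) | COC(O[Al](CC(C)C)CC(C)C)=C=C[C@H](OC(=O)[C@@H](C)CC)C/C(COCc1ccc(OC)cc1)=C\I | intermediate
24 | methyl (2Z,4R,6E)-7-iodo-6-{[(4-methoxyphenyl)methoxy]methyl}-4-{[(2S)-2-methylbutanoyl]oxy}-2-[(4,4,5,5-tetramethyl-1,3,2-dioxaborolan-2-yl)methyl]hepta-2,6-dienoate | COC(=O)/C(CB1OC(C)(C)C(C)(C)O1)=C\[C@H](OC(=O)[C@@H](C)CC)C/C(COCc1ccc(OC)cc1)=C\I | intermediate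
25 | open-chain anti allylboration adduct: methyl 2-methylidene ester with C6–O–Bpin, C7–H and C8 acyloxy (6R,7S,8R) | COC(=O)C(=C)[C@@H]([C@H](OB1OC(C)(C)C(C)(C)O1)/C=C(/CO[Si](c2ccccc2)(c2ccccc2)C(C)(C)C)C=C)[C@H](OC(=O)[C@@H](C)CC)C/C(COCc1ccc(OC)cc1)=C\I | intermediate
26 | (4R,5R)-5-[(1E)-2-({[tert-butyl(diphenyl)silyl]oxy}methyl)buta-1,3-dien-1-yl]-4-[(1R,3E)-4-iodo-3-{[(4-methoxyphenyl)methoxy]methyl}-1-{[(2S)-2-methylbutanoyl]oxy}but-3-en-1-yl]-3-methylideneoxolan-2-one | C=C1C(=O)O[C@H](/C=C(/CO[Si](c2ccccc2)(c2ccccc2)C(C)(C)C)C=C)[C@H]1[C@H](OC(=O)[C@@H](C)CC)C/C(COCc1ccc(OC)cc1)=C\I | intermediate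
27 | B-alkyl-9-BBN adduct of 26 (9-borabicyclo[3.3.1]nonan-9-yl on C2, C3 now CH2) | C=C1C(=O)O[C@H](/C=C(/CO[Si](c2ccccc2)(c2ccccc2)C(C)(C)C)CCB2C3CCCC2CCC3)[C@H]1[C@H](OC(=O)[C@@H](C)CC)C/C(COCc1ccc(OC)cc1)=C\I | intermediate
28 | (6R,7R,8R)-15-{[tert-butyl(diphenyl)silyl]oxy}-14-[(4-methoxyphenyl)methoxy]-8-{[(2S)-2-methylbutanoyl]oxy}germacra-1(10),4,11(13)-trien-12,6-olide, ring-cis at C1=C10 and C4=C5 | C=C1C(=O)O[C@@H]2/C=C(/CO[Si](c3ccccc3)(c3ccccc3)C(C)(C)C)CC/C=C(/COCc3ccc(OC)cc3)C[C@@H](OC(=O)[C@@H](C)CC)[C@@H]12 | intermediate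
29 | (6R,7R,8R)-15-{[tert-butyl(diphenyl)silyl]oxy}-14-hydroxy-8-{[(2S)-2-methylbutanoyl]oxy}germacra-1(10),4,11(13)-trien-12,6-olide | C=C1C(=O)O[C@@H]2/C=C(/CO[Si](c3ccccc3)(c3ccccc3)C(C)(C)C)CC/C=C(/CO)C[C@@H](OC(=O)[C@@H](C)CC)[C@@H]12 | intermediate
30 | (6R,7R,8R)-15-{[tert-butyl(diphenyl)silyl]oxy}-8-{[(2S)-2-methylbutanoyl]oxy}-14-oxogermacra-1(10),4,11(13)-trien-12,6-olide | C=C1C(=O)O[C@@H]2/C=C(/CO[Si](c3ccccc3)(c3ccccc3)C(C)(C)C)CC/C=C(/C=O)C[C@@H](OC(=O)[C@@H](C)CC)[C@@H]12 | intermediate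
31 | (6R,7R,8R)-15-hydroxy-8-{[(2S)-2-methylbutanoyl]oxy}-14-oxogermacra-1(10),4,11(13)-trien-12,6-olide, ring-cis at C1=C10 and C4=C5 | C=C1C(=O)O[C@@H]2/C=C(/CO)CC/C=C(/C=O)C[C@@H](OC(=O)[C@@H](C)CC)[C@@H]12 | target

**Step count and risks**

Total step count: 18 (steps 1–4 western fragment, 5–13 eastern fragment, 14 union, 15 ring closure, 16–18 end game). Longest linear sequence: 14 steps (steps 5 to 18).

Steps most likely to fail:

1. Step 15. Intermolecular coupling (oligomerisation) or protodeboronation may outrun closure of the strained ring, and the borane may also attack the lactone methylene. Fallback, setting out from 26 and returning at 28: hydroboration as in step 15 followed by oxidation of 27 with NaBO3·4H2O would give the primary C2 alcohol F1; I2, PPh3 and imidazole would give the primary iodide F2; zinc insertion (Zn dust, LiCl, THF, 40 °C), which leaves the vinyl iodide alone, would give the alkylzinc iodide F3; Pd2(dba)3 and SPhos in THF/NMP under high dilution would then close the ring by intramolecular Negishi coupling to 28.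

2. Step 14. The aldehyde may add to the wrong face of the allylboronate relative to C8 (anti to the C8 oxygen instead of anti to the C9 chain), giving the 6S,7S lactone. Fallback, setting out from 17 and returning at 26: alkynylation with the antipodal (R,R)-ProPhenol would give the 4S hydroxy ynoate F4; TESCl and imidazole its triethylsilyl ether F5; hydroalumination and borylmethylation as in step 13 the 4S allylboronate F6; allylboration of 7 and lactonisation as in step 14, now on the mirror-image face, the 6R,7S,8S silyl ether lactone F7; PPTS in MeOH the 8S alcohol F8; Mitsunobu esterification with 20 (PPh3, DIAD, toluene, 0 °C) inverts C8 and gives 26.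

3. Step 13. The hydride reagent may reduce the 2-methylbutanoate or expel the propargylic acyloxy group instead of adding cleanly to the ynoate. Fallback, setting out from 19 and returning at 26, with the acylation moved behind the union: TESCl and imidazole would give the 4R triethylsilyl ether F9; hydroalumination and borylmethylation as in step 13 the 4R allylboronate F10; allylboration of 7 and lactonisation as in step 14 the 8R silyl ether lactone F11; PPTS in MeOH the 8R alcohol F12; esterification with 20 (DCC, DMAP) proceeds with retention and gives 26.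

Further compounds

F1 | step 15 | primary C2 alcohol: 26 with a 2-hydroxyethyl group in place of the vinyl group | C=C1C(=O)O[C@H](/C=C(/CO[Si](c2ccccc2)(c2ccccc2)C(C)(C)C)CCO)[C@H]1[C@H](OC(=O)[C@@H](C)CC)C/C(COCc1ccc(OC)cc1)=C\I
F2 | step 15 | primary C2 iodide: 26 with a 2-iodoethyl group in place of the vinyl group | C=C1C(=O)O[C@H](/C=C(/CO[Si](c2ccccc2)(c2ccccc2)C(C)(C)C)CCI)[C@H]1[C@H](OC(=O)[C@@H](C)CC)C/C(COCc1ccc(OC)cc1)=C\I
F3 | step 15 | alkylzinc iodide: 26 with a 2-(iodozincio)ethyl group in place of the vinyl group | C=C1C(=O)O[C@H](/C=C(/CO[Si](c2ccccc2)(c2ccccc2)C(C)(C)C)CC[Zn]I)[C@H]1[C@H](OC(=O)[C@@H](C)CC)C/C(COCc1ccc(OC)cc1)=C\I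
F4 | step 14 | methyl (4S,6E)-4-hydroxy-7-iodo-6-{[(4-methoxyphenyl)methoxy]methyl}hept-6-en-2-ynoate | COC(=O)C#C[C@@H](O)C/C(COCc1ccc(OC)cc1)=C\I
F5 | step 14 | methyl (4S,6E)-7-iodo-6-{[(4-methoxyphenyl)methoxy]methyl}-4-[(triethylsilyl)oxy]hept-6-en-2-ynoate | COC(=O)C#C[C@@H](O[Si](CC)(CC)CC)C/C(COCc1ccc(OC)cc1)=C\I
F6 | step 14 | methyl (2Z,4S,6E)-7-iodo-6-{[(4-methoxyphenyl)methoxy]methyl}-2-[(4,4,5,5-tetramethyl-1,3,2-dioxaborolan-2-yl)methyl]-4-[(triethylsilyl)oxy]hepta-2,6-dienoate | COC(=O)/C(CB1OC(C)(C)C(C)(C)O1)=C\[C@@H](O[Si](CC)(CC)CC)C/C(COCc1ccc(OC)cc1)=C\I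
F7 | step 14 | 6R,7S,8S lactone: C8 epimer of 26 with triethylsilyloxy in place of the acyloxy group | C=C1C(=O)O[C@H](/C=C(/CO[Si](c2ccccc2)(c2ccccc2)C(C)(C)C)C=C)[C@H]1[C@@H](O[Si](CC)(CC)CC)C/C(COCc1ccc(OC)cc1)=C\I
F8 | step 14 | 6R,7R,8S lactone with free C8 hydroxyl | C=C1C(=O)O[C@H](/C=C(/CO[Si](c2ccccc2)(c2ccccc2)C(C)(C)C)C=C)[C@H]1[C@@H](O)C/C(COCc1ccc(OC)cc1)=C\I
F9 | step 13 | methyl (4R,6E)-7-iodo-6-{[(4-methoxyphenyl)methoxy]methyl}-4-[(triethylsilyl)oxy]hept-6-en-2-ynoate | COC(=O)C#C[C@H](O[Si](CC)(CC)CC)C/C(COCc1ccc(OC)cc1)=C\I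
F10 | step 13 | methyl (2Z,4R,6E)-7-iodo-6-{[(4-methoxyphenyl)methoxy]methyl}-2-[(4,4,5,5-tetramethyl-1,3,2-dioxaborolan-2-yl)methyl]-4-[(triethylsilyl)oxy]hepta-2,6-dienoate | COC(=O)/C(CB1OC(C)(C)C(C)(C)O1)=C\[C@H](O[Si](CC)(CC)CC)C/C(COCc1ccc(OC)cc1)=C\I
F11 | step 13 | 6R,7S,8R lactone: 26 with triethylsilyloxy in place of the acyloxy group | C=C1C(=O)O[C@H](/C=C(/CO[Si](c2ccccc2)(c2ccccc2)C(C)(C)C)C=C)[C@H]1[C@H](O[Si](CC)(CC)CC)C/C(COCc1ccc(OC)cc1)=C\I
F12 | step 13 | 6R,7R,8R lactone with free C8 hydroxyl | C=C1C(=O)O[C@H](/C=C(/CO[Si](c2ccccc2)(c2ccccc2)C(C)(C)C)C=C)[C@H]1[C@H](O)C/C(COCc1ccc(OC)cc1)=C\I
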